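## Retrosynthetic overview
1. The target comes from a fully protected enal by one acid hydrolysis (two MOM ethers, one trityl ether); the enal comes from a benzodioxine-6-carbaldehyde by Wittig two-carbon homologation.
2. The 1,4-dioxane ring is the only ring made (both arenes are bought). It is closed by intramolecular Cu-catalysed aryl C–O coupling of a threo (1R,2R)-1-aryl-2-(2-iodoaryloxy)propan-1-ol, which leaves both stereocentres untouched.
3. The threo diol comes from LiBH4 cleavage of an Evans syn-aldol adduct. The key C–C bond (C2–C3 of the dioxane) is made by the boron aldol of an N-(aryloxyacetyl)oxazolidinone with 3-methoxy-4,5-bis(MOM-oxy)benzaldehyde, which sets both stereocentres.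
4. The imide comes from 5-iodovanillin, ethyl bromoacetate and (S)-4-benzyl-2-oxazolidinone; the aldehyde comes from 5-hydroxyvanillin.

Assumption: 5-iodovanillin, 5-hydroxyvanillin and (S)-4-benzyl-2-oxazolidinone are bought; TBS = tert-butyldimethylsilyl, MOM = methoxymethyl, Tr = triphenylmethyl; in benzodioxine names C-2 carries the CH2O group and C-3 the aryl group.

## Route

Step 1
Reactants: 1 5-iodovanillin
Product: 2 4-(hydroxymethyl)-2-iodo-6-methoxyphenol
Conditions: NaBH4, EtOH, 0 °C → rt; aq NH4Cl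
Reagents that add atoms: none
Why: Chemoselective borohydride reduction of the aryl aldehyde stores the formyl group at the alcohol level so it cannot compete in the later aldol reaction.

Step 2
Reactants: 2 4-(hydroxymethyl)-2-iodo-6-methoxyphenol
Product: 3 ethyl 2-[4-(hydroxymethyl)-2-iodo-6-methoxyphenoxy]acetate
Conditions: BrCH2CO2Et (1.1 equiv), K2CO3, acetone, reflux
Reagents that add atoms: ethyl bromoacetate, CCOC(=O)CBr
Why: Williamson ether synthesis in which only the phenol is deprotonated by carbonate, so the benzylic alcohol is not alkylated.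

Step 3
Reactants: 3 ethyl 2-[4-(hydroxymethyl)-2-iodo-6-methoxyphenoxy]acetate
Product: 4 ethyl 2-[4-(TBSO-methyl)-2-iodo-6-methoxyphenoxy]acetate
Conditions: TBSCl, imidazole, DMF, rt
Reagents that add atoms: tert-butyldimethylsilyl chloride, CC(C)(C)[Si](C)(C)Cl
Why: Standard imidazole-promoted silylation of a primary alcohol gives a silyl ether that survives base, boron triflate, hydride and the copper coupling.

Step 4
Reactants: 4 ethyl 2-[4-(TBSO-methyl)-2-iodo-6-methoxyphenoxy]acetate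
Product: 5 2-[4-(TBSO-methyl)-2-iodo-6-methoxyphenoxy]acetic acid
Conditions: LiOH·H2O, THF/H2O 3:1, 0 °C → rt; cold 0.5 M HCl to pH 4
Reagents that add atoms: lithium hydroxide, [Li+].[OH-]
Why: Ester saponification (BAc2), to which the alkyl TBS ether and the aryl iodide are inert.

Step 5
Reactants: 5 2-[4-(TBSO-methyl)-2-iodo-6-methoxyphenoxy]acetic acid; 6 (S)-4-benzyl-2-oxazolidinone
Product: 8 (S)-4-benzyl-3-{2-[4-(TBSO-methyl)-2-iodo-6-methoxyphenoxy]acetyl}oxazolidin-2-one, via mixed pivalic anhydride 7 (not isolated)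
Conditions: PivCl, Et3N, THF, −20 °C, 1 h; then 6, LiCl, −20 °C → rt
Reagents that add atoms: pivaloyl chloride, CC(C)(C)C(Cl)=O (its atoms stay in 7 only)
Why: Mixed-anhydride N-acylation in which the oxazolidinone attacks the unhindered aryloxyacetyl carbonyl, and no organolithium is used that could touch the aryl iodide.

Step 6
Reactants: 9 3,4-dihydroxy-5-methoxybenzaldehyde
Product: 10 3-methoxy-4,5-bis(methoxymethoxy)benzaldehyde
Conditions: MOMCl (3 equiv), iPr2NEt (4 equiv), DMAP (cat.), CH2Cl2, 0 °C → rt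
Reagents that add atoms: chloromethyl methyl ether, COCCl
Why: O-Alkylation of both phenols gives base-, hydride- and copper-stable MOM acetals on the catechol.

Step 7
Reactants: 8 (S)-4-benzyl-3-{2-[4-(TBSO-methyl)-2-iodo-6-methoxyphenoxy]acetyl}oxazolidin-2-one; 10 3-methoxy-4,5-bis(methoxymethoxy)benzaldehyde
Product: 13 (S)-4-benzyl-3-[(2S,3R)-3-hydroxy-2-[4-(TBSO-methyl)-2-iodo-6-methoxyphenoxy]-3-[3-methoxy-4,5-bis(MOM-oxy)phenyl]propanoyl]oxazolidin-2-one, via Z-dibutylboron enolate 11 (not isolated), via dibutylboron aldolate 12 (not isolated)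
Conditions: Bu2BOTf (1.15 equiv), iPr2NEt (1.3 equiv), CH2Cl2, −78 → 0 °C; 10 (1.2 equiv), −78 → 0 °C; pH 7 buffer, MeOH, 30% H2O2, 0 °C
Reagents that add atoms: dibutylboron triflate, CCCCB(CCCC)OS(=O)(=O)C(F)(F)F (boron stays in 11 and 12 only)
Why: Evans syn aldol reaction, in which the Z-boron enolate adds through a chair Zimmerman–Traxler transition state on the face away from the benzyl group of the (S)-auxiliary, setting both stereocentres as (2S,3R).

Step 8
Reactants: 13 the syn-aldol adduct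
Product: 14 (1R,2R)-2-[4-(TBSO-methyl)-2-iodo-6-methoxyphenoxy]-1-[3-methoxy-4,5-bis(MOM-oxy)phenyl]propane-1,3-diol
Conditions: LiBH4, MeOH (1.5 equiv), THF, 0 °C
Reagents that add atoms: none
Why: Reductive cleavage of the N-acyl oxazolidinone at the exocyclic carbonyl gives the threo 1,3-diol and returns the auxiliary; no stereocentre is touched, and the C-2 descriptor changes from S to R only through CIP priorities.

Step 9
Reactants: 14 the (1R,2R)-1,3-diol
Product: 15 (1R,2R)-2-[4-(TBSO-methyl)-2-iodo-6-methoxyphenoxy]-1-[3-methoxy-4,5-bis(MOM-oxy)phenyl]-3-(trityloxy)propan-1-ol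
Conditions: TrCl (1.2 equiv), Et3N, DMAP (cat.), CH2Cl2, rt
Reagents that add atoms: trityl chloride, ClC(c1ccccc1)(c1ccccc1)c1ccccc1
Why: Tritylation is selective for the primary hydroxyl on steric grounds and gives a non-migrating ether, so the secondary benzylic alkoxide is the only nucleophile in the ring closure.

Step 10
Reactants: 15 the trityl ether
Product: 16 (2R,3R)-6-(TBSO-methyl)-8-methoxy-3-[3-methoxy-4,5-bis(MOM-oxy)phenyl]-2-(trityloxymethyl)-2,3-dihydro-1,4-benzodioxine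
Conditions: CuI (10 mol %), 3,4,7,8-tetramethyl-1,10-phenanthroline (20 mol %), Cs2CO3 (2 equiv), toluene, 100 °C, Ar
Reagents that add atoms: none
Why: Intramolecular Ullmann-type aryl C–O coupling forms the six-membered ring at the aryl carbon, so the carbinol C–O bond is never broken and the threo (1R,2R) alcohol gives the trans (2R,3R) benzodioxine with retention.

Step 11
Reactants: 16 the silyl-protected benzodioxine
Product: 17 [(2R,3R)-8-methoxy-3-[3-methoxy-4,5-bis(MOM-oxy)phenyl]-2-(trityloxymethyl)-2,3-dihydro-1,4-benzodioxin-6-yl]methanol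
Conditions: TBAF (1.2 equiv), THF, 0 °C → rt
Reagents that add atoms: none
Why: Fluoride desilylation frees only the benzylic alcohol because trityl and MOM ethers are inert to fluoride.

Step 12
Reactants: 17 the benzylic alcohol
Product: 18 (2R,3R)-8-methoxy-3-[3-methoxy-4,5-bis(MOM-oxy)phenyl]-2-(trityloxymethyl)-2,3-dihydro-1,4-benzodioxine-6-carbaldehyde
Conditions: activated MnO2 (15 equiv), CH2Cl2, rt
Reagents that add atoms: none
Why: Manganese dioxide oxidation of the only free (benzylic) alcohol stops cleanly at the aldehyde.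

Step 13
Reactants: 18 the benzodioxine-6-carbaldehyde
Product: 19 (E)-3-[(2R,3R)-8-methoxy-3-[3-methoxy-4,5-bis(MOM-oxy)phenyl]-2-(trityloxymethyl)-2,3-dihydro-1,4-benzodioxin-6-yl]prop-2-enal
Conditions: Ph3P=CHCHO (1.3 equiv), toluene, 85 °C
Reagents that add atoms: (triphenylphosphoranylidene)acetaldehyde, O=CC=P(c1ccccc1)(c1ccccc1)c1ccccc1
Why: Wittig olefination with a stabilised ylide gives the E-configured cinnamaldehyde under neutral conditions.

Step 14
Reactants: 19 the protected enal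
Product: 20 (E)-3-[(2R,3R)-3-(3,4-dihydroxy-5-methoxyphenyl)-2-(hydroxymethyl)-8-methoxy-2,3-dihydro-1,4-benzodioxin-6-yl]prop-2-enal
Conditions: 3 M aq HCl/THF 1:2, rt → 40 °C, Ar
Reagents that add atoms: none
Why: Acid-catalysed hydrolysis of the two MOM acetals and solvolysis of the trityl ether (cation trapped by water) release the catechol and the primary alcohol without a bond-forming event at either stereocentre.

## Compound list
1 | 5-iodovanillin (4-hydroxy-3-iodo-5-methoxybenzaldehyde) | COc1cc(C=O)cc(I)c1O | starting material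
2 | 4-(hydroxymethyl)-2-iodo-6-methoxyphenol | COc1cc(CO)cc(I)c1O | intermediate
3 | ethyl 2-[4-(hydroxymethyl)-2-iodo-6-methoxyphenoxy]acetate | CCOC(=O)COc1c(I)cc(CO)cc1OC | intermediate
4 | ethyl 2-[4-(TBSO-methyl)-2-iodo-6-methoxyphenoxy]acetate | CCOC(=O)COc1c(I)cc(CO[Si](C)(C)C(C)(C)C)cc1OC | intermediate
5 | 2-[4-(TBSO-methyl)-2-iodo-6-methoxyphenoxy]acetic acid | OC(=O)COc1c(I)cc(CO[Si](C)(C)C(C)(C)C)cc1OC | intermediate
6 | (S)-4-benzyl-2-oxazolidinone | O=C1N[C@@H](Cc2ccccc2)CO1 | starting material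
7 | mixed pivalic anhydride of 5 (not isolated) | CC(C)(C)C(=O)OC(=O)COc1c(I)cc(CO[Si](C)(C)C(C)(C)C)cc1OC | intermediate
8 | (S)-4-benzyl-3-{2-[4-(TBSO-methyl)-2-iodo-6-methoxyphenoxy]acetyl}oxazolidin-2-one | O=C1OC[C@H](Cc2ccccc2)N1C(=O)COc3c(I)cc(CO[Si](C)(C)C(C)(C)C)cc3OC | intermediate
9 | 3,4-dihydroxy-5-methoxybenzaldehyde (5-hydroxyvanillin) | COc1cc(C=O)cc(O)c1O | starting material
10 | 3-methoxy-4,5-bis(methoxymethoxy)benzaldehyde | COCOc1cc(C=O)cc(OC)c1OCOC | intermediate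
11 | Z-dibutylboron enolate of 8 (not isolated) | CCCCB(CCCC)O/C(N1C(=O)OC[C@@H]1Cc2ccccc2)=C\Oc3c(I)cc(CO[Si](C)(C)C(C)(C)C)cc3OC | intermediate
12 | dibutylboron aldolate of 13 (not isolated) | O=C1OC[C@H](Cc2ccccc2)N1C(=O)[C@@H](Oc3c(I)cc(CO[Si](C)(C)C(C)(C)C)cc3OC)[C@H](OB(CCCC)CCCC)c4cc(OC)c(OCOC)c(OCOC)c4 | intermediate
13 | (S)-4-benzyl-3-[(2S,3R)-3-hydroxy-2-[4-(TBSO-methyl)-2-iodo-6-methoxyphenoxy]-3-[3-methoxy-4,5-bis(MOM-oxy)phenyl]propanoyl]oxazolidin-2-one | O=C1OC[C@H](Cc2ccccc2)N1C(=O)[C@@H](Oc3c(I)cc(CO[Si](C)(C)C(C)(C)C)cc3OC)[C@H](O)c4cc(OC)c(OCOC)c(OCOC)c4 | intermediate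
14 | (1R,2R)-2-[4-(TBSO-methyl)-2-iodo-6-methoxyphenoxy]-1-[3-methoxy-4,5-bis(MOM-oxy)phenyl]propane-1,3-diol | OC[C@@H](Oc1c(I)cc(CO[Si](C)(C)C(C)(C)C)cc1OC)[C@H](O)c1cc(OC)c(OCOC)c(OCOC)c1 | intermediate
15 | (1R,2R)-2-[4-(TBSO-methyl)-2-iodo-6-methoxyphenoxy]-1-[3-methoxy-4,5-bis(MOM-oxy)phenyl]-3-(trityloxy)propan-1-ol | C(c1ccccc1)(c1ccccc1)(c1ccccc1)OC[C@@H](Oc1c(I)cc(CO[Si](C)(C)C(C)(C)C)cc1OC)[C@H](O)c1cc(OC)c(OCOC)c(OCOC)c1 | intermediate
16 | (2R,3R)-6-(TBSO-methyl)-8-methoxy-3-[3-methoxy-4,5-bis(MOM-oxy)phenyl]-2-(trityloxymethyl)-2,3-dihydro-1,4-benzodioxine | C(c1ccccc1)(c1ccccc1)(c1ccccc1)OC[C@H]1Oc2c(OC)cc(CO[Si](C)(C)C(C)(C)C)cc2O[C@@H]1c1cc(OC)c(OCOC)c(OCOC)c1 | intermediate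
17 | [(2R,3R)-8-methoxy-3-[3-methoxy-4,5-bis(MOM-oxy)phenyl]-2-(trityloxymethyl)-2,3-dihydro-1,4-benzodioxin-6-yl]methanol | C(c1ccccc1)(c1ccccc1)(c1ccccc1)OC[C@H]1Oc2c(OC)cc(CO)cc2O[C@@H]1c1cc(OC)c(OCOC)c(OCOC)c1 | intermediate
18 | (2R,3R)-8-methoxy-3-[3-methoxy-4,5-bis(MOM-oxy)phenyl]-2-(trityloxymethyl)-2,3-dihydro-1,4-benzodioxine-6-carbaldehyde | C(c1ccccc1)(c1ccccc1)(c1ccccc1)OC[C@H]1Oc2c(OC)cc(C=O)cc2O[C@@H]1c1cc(OC)c(OCOC)c(OCOC)c1 | intermediate
19 | (E)-3-[(2R,3R)-8-methoxy-3-[3-methoxy-4,5-bis(MOM-oxy)phenyl]-2-(trityloxymethyl)-2,3-dihydro-1,4-benzodioxin-6-yl]prop-2-enal | C(c1ccccc1)(c1ccccc1)(c1ccccc1)OC[C@H]1Oc2c(OC)cc(/C=C/C=O)cc2O[C@@H]1c1cc(OC)c(OCOC)c(OCOC)c1 | intermediate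
20 | (E)-3-[(2R,3R)-3-(3,4-dihydroxy-5-methoxyphenyl)-2-(hydroxymethyl)-8-methoxy-2,3-dihydro-1,4-benzodioxin-6-yl]prop-2-enal | OC[C@H]1Oc2c(OC)cc(/C=C/C=O)cc2O[C@@H]1c1cc(OC)c(O)c(O)c1 | target

## Step count and risks
Total steps: 14. Longest linear sequence: 13 (steps 1–5 and 7–14 from 5-iodovanillin); step 6 is a one-step side branch.

Step 10 (copper ring closure) is the first risk: the hindered secondary benzylic alkoxide may couple slowly, and the aryl iodide may be reduced instead. The fallback sets out from 15 and comes back at 16. Miyaura borylation of the iodide (B2pin2, PdCl2(dppf), KOAc, dioxane, 80 °C) gives the aryl pinacol boronate F1. An intramolecular Chan–Lam oxidative etherification (Cu(OAc)2, pyridine, 4 Å sieves, O2, CH2Cl2, rt to 40 °C) then forms the same aryl–oxygen bond without carbonate base or heating. The carbinol C–O bond is again untouched, so the (2R,3R) configuration is kept.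

Step 13 (Wittig) is the second risk: the electron-rich aldehyde may react sluggishly, and the product enal can be homologated a second time to the dienal. The fallback sets out from 18 and comes back at 19. Horner–Wadsworth–Emmons olefination with triethyl phosphonoacetate (LiCl, DBU, MeCN, rt) gives the ethyl (E)-propenoate ester F2. DIBAL-H (CH2Cl2, −78 °C) reduces it to the (E)-allylic alcohol F3, and MnO2 (CH2Cl2, rt) oxidises that to 19.

Step 14 (global deprotection) is the third risk: the enal and catechol see aqueous acid, the released formaldehyde can attack the electron-rich ring, and the benzylic ring C–O bond at C-3 could open reversibly and erode the trans ratio. The fallback sets out from 18 and comes back at 20. The same acid hydrolysis (3 M HCl/THF) is run on the more robust aldehyde 18 to give the fully deprotected aldehyde F4. The Wittig reaction with Ph3P=CHCHO (THF/toluene, 70 °C) is then the last step; the stabilised ylide is not basic enough to be quenched by the phenols, and the enal never meets acid.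

## Further compounds
F1 | step 10 | (1R,2R)-2-[4-(TBSO-methyl)-2-methoxy-6-(4,4,5,5-tetramethyl-1,3,2-dioxaborolan-2-yl)phenoxy]-1-[3-methoxy-4,5-bis(MOM-oxy)phenyl]-3-(trityloxy)propan-1-ol | C(c1ccccc1)(c1ccccc1)(c1ccccc1)OC[C@@H](Oc1c(B2OC(C)(C)C(C)(C)O2)cc(CO[Si](C)(C)C(C)(C)C)cc1OC)[C@H](O)c1cc(OC)c(OCOC)c(OCOC)c1
F2 | step 13 | ethyl (E)-3-[(2R,3R)-8-methoxy-3-[3-methoxy-4,5-bis(MOM-oxy)phenyl]-2-(trityloxymethyl)-2,3-dihydro-1,4-benzodioxin-6-yl]prop-2-enoate | C(c1ccccc1)(c1ccccc1)(c1ccccc1)OC[C@H]1Oc2c(OC)cc(/C=C/C(=O)OCC)cc2O[C@@H]1c1cc(OC)c(OCOC)c(OCOC)c1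
F3 | step 13 | (E)-3-[(2R,3R)-8-methoxy-3-[3-methoxy-4,5-bis(MOM-oxy)phenyl]-2-(trityloxymethyl)-2,3-dihydro-1,4-benzodioxin-6-yl]prop-2-en-1-ol | C(c1ccccc1)(c1ccccc1)(c1ccccc1)OC[C@H]1Oc2c(OC)cc(/C=C/CO)cc2O[C@@H]1c1cc(OC)c(OCOC)c(OCOC)c1
F4 | step 14 | (2R,3R)-3-(3,4-dihydroxy-5-methoxyphenyl)-2-(hydroxymethyl)-8-methoxy-2,3-dihydro-1,4-benzodioxine-6-carbaldehyde | OC[C@H]1Oc2c(OC)cc(C=O)cc2O[C@@H]1c1cc(OC)c(O)c(O)c1
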